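The eleven-membered ring is never closed as such: it is released from a cis-fused bicyclo[5.4.0]undecane by cutting the C5–C11 bond shared by its six-membered ring (C11, C1–C5) and seven-membered ring (C5–C11). The step exploits the 1,3-relationship in the target between the C11 oxygen and the C4=C5 enoate: an O–C11–C5–C4–OMs array with the mesylate trans to the C5 ester fragments in one operation to the C11 ketone, the E-enoate and the eleven-membered ring. The precursor is a tertiary C11 alcohol bearing a C5 tert-butyl ester, a C4 mesylate and the C7 silyl ether, built by ester-directed hydrogenation, Dieckmann closure, titanium aldol and SmI2 Barbier cyclisation.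

Key step: step 11

Remark on labels: ring atoms keep the labels of the target in all intermediates: C1 (bears the exocyclic methylene), C2, C3, C4=C5 (C5 bears the carboxyl), C6, C7 (angelate), C8, C9 (gem-dimethyl), C10, C11 (carbinol).
Remark on the chemistry: the C5 carboxyl is carried as its tert-butyl ester, a spectator change that fixes the regiochemistry of the Dieckmann closure, keeps the ester equatorial in the reactive chair of the key step and is unmasked at the end without hydrolysis; metal alkoxides and enolates formed by deprotonation are treated as ionised forms of the numbered compounds.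

Step 1
Reactants: 1 3,3-dimethylglutaric anhydride
Product: 2 monomethyl 3,3-dimethylglutarate (5-methoxy-3,3-dimethyl-5-oxopentanoic acid)
Conditions: MeOH, reflux
Reagents that add atoms: methanol, CO
Why: Methanol opens the symmetrical cyclic anhydride once (anhydride alcoholysis) and the carboxylic acid that is released does not react further under neutral conditions.

Step 2
Reactants: 2 monomethyl 3,3-dimethylglutarate; 3 tert-butyl 3-bromopropanoate
Product: 6 1-tert-butyl 8-methyl 6,6-dimethyl-4-oxooctanedioate (C7 ketone), via acid chloride 4 (not isolated), via organozinc bromide 5 (not isolated)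
Conditions: 2, (COCl)2, HCONMe2 (cat.), CH2Cl2, 0 °C to rt; 3, Zn, LiCl, THF, 40 °C; then Pd(PPh3)4 (5 mol%), THF, 0 °C to rt
Reagents that add atoms: none
Why: Oxalyl chloride activates the free acid, zinc inserts into the primary bromide to give the ester-stabilised zinc homoenolate, and zerovalent palladium couples the two (Negishi acylation) to a ketone that the mild organozinc does not attack further.

Step 3
Reactants: 6 keto diester
Product: 7 1-tert-butyl 8-methyl (4R)-4-hydroxy-6,6-dimethyloctanedioate (C7 carbinol)
Conditions: RuCl2[(S)-BINAP] (0.5 mol%), H2 (50 atm), MeOH, 50 °C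
Reagents that add atoms: none
Why: Ester-directed asymmetric hydrogenation of a 4-oxo ester (Noyori type): ketone and tert-butyl ester carbonyl chelate ruthenium, and the (S)-BINAP ligand, chosen by analogy with simple 4-oxo esters, should deliver hydrogen to the face that gives the (R)-carbinol, which is C7 in its final spatial arrangement.

Step 4
Reactants: 7 hydroxy diester
Product: 9 tert-butyl (6R)-6-hydroxy-4,4-dimethyl-2-oxocycloheptane-1-carboxylate (C5 stereolabile), via δ-lactone 8 (not isolated)
Conditions: KOtBu (3.0 equiv), THF, 0 °C to rt; 1 M HCl, 0 °C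
Reagents that add atoms: none
Why: The C7 alkoxide first closes the six-membered lactone on the methyl ester, the tert-butyl ester enolate then attacks the lactone carbonyl in a 5-exo mode and the bridged hemiketal alkoxide opens to the seven-membered β-keto ester (Dieckmann-type intramolecular Claisen condensation), driven by deprotonation of the product; the hindered tert-butyl ester cannot act as the electrophile, which fixes the regiochemistry.

Step 5
Reactants: 9 hydroxy β-keto ester
Product: 10 tert-butyl (6R)-6-[(tert-butyldimethylsilyl)oxy]-4,4-dimethyl-2-oxocycloheptane-1-carboxylate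
Conditions: TBSCl, imidazole, HCONMe2, rt
Reagents that add atoms: tert-butyldimethylsilyl chloride, CC(C)(C)[Si](C)(C)Cl
Why: Standard silylation of the secondary alcohol; any transannular hemiketal form is drained through the open hydroxy ketone, and the β-keto ester is not silylated by this mild reagent pair.

Step 6
Reactants: 11 4-chlorobutan-1-ol
Product: 12 4-chlorobutanal
Conditions: TEMPO (2,2,6,6-tetramethylpiperidin-1-oxyl, 5 mol%), PhI(OAc)2, CH2Cl2, rt
Reagents that add atoms: none
Why: The TEMPO-catalysed oxidation stops cleanly at the aldehyde and leaves the primary chloride untouched.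

Step 7
Reactants: 10 silyloxy β-keto ester; 12 4-chlorobutanal
Product: 13 tert-butyl (1S,6S)-6-[(tert-butyldimethylsilyl)oxy]-1-[(1R)-4-chloro-1-hydroxybutyl]-4,4-dimethyl-2-oxocycloheptane-1-carboxylate (4R,5S,7S in target labels)
Conditions: TiCl4, iPr2NEt, CH2Cl2, −78 °C; then 12, −78 °C; aq. NH4Cl
Reagents that add atoms: none
Why: Soft enolisation gives the chelated trichlorotitanium enolate of the β-keto ester, which adds to the titanium-bound aldehyde and is held as the aldolate until quench (titanium aldol addition); C5 should be set by attack anti to the axial C9 methyl group of the ring chair in which the C7 silyloxy group is equatorial, which places the new chain cis to that silyloxy group, and C4 by the aldehyde chain pointing to the ester flank of the chelate and not to the ring, which makes the C4 oxygen trans to the ester in the later six-membered ring.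

Step 8
Reactants: 13 aldol adduct
Product: 14 tert-butyl (1S,6S)-6-[(tert-butyldimethylsilyl)oxy]-1-[(1R)-4-chloro-1-(methanesulfonyloxy)butyl]-4,4-dimethyl-2-oxocycloheptane-1-carboxylate
Conditions: MsCl, Et3N, CH2Cl2, −20 to 0 °C
Reagents that add atoms: methanesulfonyl chloride, CS(=O)(=O)Cl
Why: Mesylation through sulfene works even for the hindered secondary alcohol next to the quaternary carbon, installs the leaving group before the tertiary hydroxyl exists so that no selectivity is needed, and removes the free hydroxyl that could quench an organosamarium or close a tetrahydrofuran.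

Step 9
Reactants: 14 chloro mesylate
Product: 15 tert-butyl (1S,6S)-6-[(tert-butyldimethylsilyl)oxy]-1-[(1R)-4-iodo-1-(methanesulfonyloxy)butyl]-4,4-dimethyl-2-oxocycloheptane-1-carboxylate
Conditions: NaI, acetone, reflux
Reagents that add atoms: sodium iodide, [Na+].[I-]
Why: Finkelstein exchange (SN2) at the primary chloride; the secondary mesylate flanked by a quaternary carbon cannot be displaced.

Step 10
Reactants: 15 iodo mesylate
Product: 16 tert-butyl (1S,3S,7S,11R)-3-[(tert-butyldimethylsilyl)oxy]-7-hydroxy-11-(methanesulfonyloxy)-5,5-dimethylbicyclo[5.4.0]undecane-1-carboxylate (cis-fused; C11 hydroxyl cis to the C5 ester; C4 mesylate trans to it; 4R,5S,7S,11S in target labels)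
Conditions: SmI2 (2.2 equiv), THF, −78 to −20 °C; aq. NH4Cl
Reagents that add atoms: none
Why: SmI2 reduces the primary iodide and the resulting organosamarium adds to the C11 ketone while trivalent samarium bridges the ketone and ester oxygens (intramolecular samarium Barbier reaction), so C1 arrives on the face of its C4 tether and the new C11 hydroxyl is cis to the ester with a cis ring fusion; the hindered mesylate is not reduced.

Step 11
Reactants: 16 cis-fused hydroxy mesylate
Product: 17 tert-butyl (1E,10S)-10-[(tert-butyldimethylsilyl)oxy]-8,8-dimethyl-6-oxocycloundec-1-ene-1-carboxylate (C11 ketone, E-configured C4=C5 enoate, 7S silyl ether)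
Conditions: KN(SiMe3)2 (1.1 equiv), THF, −78 to 0 °C; aq. NH4Cl
Reagents that add atoms: none
Why: KN(SiMe3)2 deprotonates the tertiary C11 hydroxyl; the alkoxide lone pair pushes into the C5–C11 σ bond, which breaks as the C4=C5 π bond forms and mesylate leaves from C4, all three bonds anti-periplanar in one chair of the six-membered ring. The closest known reaction type is the Grob (Wharton) fragmentation of cyclic 1,3-hydroxy sulfonates to medium-ring unsaturated ketones. The eleven-membered ring is not formed by a cyclisation but by ring expansion: scission of the bond shared by the six- and seven-membered rings merges them, so no end-to-end closure mode is involved. No new stereocentre arises; C4, C5 and C11 are erased and C7 is untouched. The step needs E geometry (C3 cis to C6, ester trans to C3) and the concerted path ahead of retro-aldol cleavage followed by E1cB elimination: the mesylate, being trans to the ester, is equatorial and anti to C5–C11 in the chair that keeps the bulky tert-butyl ester equatorial and C6 axial, and with the leaving group already aligned at low temperature the elimination should keep pace with C–C cleavage.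

Step 12
Reactants: 17 silyloxy keto enoate
Product: 18 tert-butyl (1E,10S)-10-hydroxy-8,8-dimethyl-6-oxocycloundec-1-ene-1-carboxylate
Conditions: HF·pyridine, pyridine, THF, 0 °C to rt
Reagents that add atoms: none
Why: Buffered fluoride cleaves the secondary silyl ether (desilylation) without touching the tert-butyl enoate or enolising the ketone.

Step 13
Reactants: 18 hydroxy ketone; 19 angelic acid, (2Z)-2-methylbut-2-enoic acid
Product: 21 tert-butyl (1E,10S)-8,8-dimethyl-10-{[(2Z)-2-methylbut-2-enoyl]oxy}-6-oxocycloundec-1-ene-1-carboxylate, via mixed anhydride 20 (not isolated)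
Conditions: 19, 2,4,6-trichlorobenzoyl chloride, Et3N, toluene, rt; then 18, toluene, 75 °C
Reagents that add atoms: none
Why: The preformed mixed anhydride of angelic acid and 2,4,6-trichlorobenzoic acid acylates the C7 hydroxyl on heating (Yamaguchi-type esterification run without a nucleophilic amine catalyst), which avoids the Z-to-E isomerisation to the tiglate; the saturated ketone present at this stage tolerates the heating.

Step 14
Reactants: 21 angelate ketone
Product: 24 tert-butyl (1E,10S)-8,8-dimethyl-5-methylidene-10-{[(2Z)-2-methylbut-2-enoyl]oxy}-6-oxocycloundec-1-ene-1-carboxylate (exocyclic methylene at C1), via Mannich base 22 (not isolated), via ammonium iodide 23 (not isolated)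
Conditions: LiN(SiMe3)2 (1.1 equiv), THF, −78 °C; CH2=NMe2+ I−, −78 °C to rt; MeI, CH2Cl2, rt; aq. NaHCO3, rt
Reagents that add atoms: N,N-dimethylmethyleneiminium iodide (Eschenmoser's salt), C=[N+](C)C.[I-]
Why: Kinetic deprotonation by the bulky amide occurs at C1 and not at the neopentyl-like C10, the enolate is aminomethylated by the iminium salt (Mannich reaction), and quaternisation followed by mild base elimination unveils the exocyclic methylene just before it is needed.

Step 15
Reactants: 24 exo-methylene ketone
Product: 25 tert-butyl (1E,6S,10S)-6-hydroxy-8,8-dimethyl-5-methylidene-10-{[(2Z)-2-methylbut-2-enoyl]oxy}cycloundec-1-ene-1-carboxylate (7S,11S in target labels)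
Conditions: (R)-Me-CBS oxazaborolidine [(3aR)-1-methyl-3,3-diphenyltetrahydro-1H,3H-pyrrolo[1,2-c][1,3,2]oxazaborole] (0.5 equiv), catecholborane (2 equiv), toluene, −78 °C; MeOH, aq. NaHCO3
Reagents that add atoms: none
Why: Corey–Bakshi–Shibata reduction: the ketone binds the oxazaborolidine with the alkenyl side (C1) as the large group, so the (R)-catalyst should deliver hydride from catecholborane to the face that gives the (11S) carbinol, and at low temperature only 1,2-reduction is expected.

Step 16
Reactants: 25 tert-butyl ester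
Product: 27 (1E,6S,10S)-6-hydroxy-8,8-dimethyl-5-methylidene-10-{[(2Z)-2-methylbut-2-enoyl]oxy}cycloundec-1-ene-1-carboxylic acid (target), via bis-silyl derivative 26 (not isolated)
Conditions: TMSOTf, 2,6-lutidine, CH2Cl2, 0 °C; then aq. citric acid, THF, rt
Reagents that add atoms: none
Why: The silyl triflate converts the tert-butyl ester into the trimethylsilyl ester with loss of 2-methylpropene and silylates the allylic hydroxyl in passing (silyl-triflate ester cleavage), and mild aqueous acid then frees acid and alcohol without the hydrolytic conditions that would threaten the angelate.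

Compound list
1 | 3,3-dimethylglutaric anhydride (4,4-dimethyloxane-2,6-dione) | CC1(C)CC(=O)OC(=O)C1 | starting material
2 | 5-methoxy-3,3-dimethyl-5-oxopentanoic acid | COC(=O)CC(C)(C)CC(=O)O | intermediate
3 | tert-butyl 3-bromopropanoate | CC(C)(C)OC(=O)CCBr | starting material
4 | methyl 5-chloro-3,3-dimethyl-5-oxopentanoate | COC(=O)CC(C)(C)CC(=O)Cl | intermediate (not isolated)
5 | (3-tert-butoxy-3-oxopropyl)zinc bromide | CC(C)(C)OC(=O)CC[Zn]Br | intermediate (not isolated)
6 | 1-tert-butyl 8-methyl 6,6-dimethyl-4-oxooctanedioate | COC(=O)CC(C)(C)CC(=O)CCC(=O)OC(C)(C)C | intermediate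
7 | 1-tert-butyl 8-methyl (4R)-4-hydroxy-6,6-dimethyloctanedioate | COC(=O)CC(C)(C)C[C@H](O)CCC(=O)OC(C)(C)C | intermediate
8 | tert-butyl 3-[(2R)-4,4-dimethyl-6-oxooxan-2-yl]propanoate | O=C1CC(C)(C)C[C@@H](CCC(=O)OC(C)(C)C)O1 | intermediate (not isolated)
9 | tert-butyl (6R)-6-hydroxy-4,4-dimethyl-2-oxocycloheptane-1-carboxylate (ester-bearing carbon stereolabile) | CC(C)(C)OC(=O)C1C[C@@H](O)CC(C)(C)CC1=O | intermediate
10 | tert-butyl (6R)-6-[(tert-butyldimethylsilyl)oxy]-4,4-dimethyl-2-oxocycloheptane-1-carboxylate (ester-bearing carbon stereolabile) | CC(C)(C)OC(=O)C1C[C@@H](O[Si](C)(C)C(C)(C)C)CC(C)(C)CC1=O | intermediate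
11 | 4-chlorobutan-1-ol | OCCCCCl | starting material
12 | 4-chlorobutanal | O=CCCCCl | intermediate
13 | tert-butyl (1S,6S)-6-[(tert-butyldimethylsilyl)oxy]-1-[(1R)-4-chloro-1-hydroxybutyl]-4,4-dimethyl-2-oxocycloheptane-1-carboxylate | ClCCC[C@@H](O)[C@@]1(C(=O)OC(C)(C)C)C[C@@H](O[Si](C)(C)C(C)(C)C)CC(C)(C)CC1=O | intermediate
14 | tert-butyl (1S,6S)-6-[(tert-butyldimethylsilyl)oxy]-1-[(1R)-4-chloro-1-(methanesulfonyloxy)butyl]-4,4-dimethyl-2-oxocycloheptane-1-carboxylate | ClCCC[C@@H](OS(C)(=O)=O)[C@@]1(C(=O)OC(C)(C)C)C[C@@H](O[Si](C)(C)C(C)(C)C)CC(C)(C)CC1=O | intermediate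
15 | tert-butyl (1S,6S)-6-[(tert-butyldimethylsilyl)oxy]-1-[(1R)-4-iodo-1-(methanesulfonyloxy)butyl]-4,4-dimethyl-2-oxocycloheptane-1-carboxylate | ICCC[C@@H](OS(C)(=O)=O)[C@@]1(C(=O)OC(C)(C)C)C[C@@H](O[Si](C)(C)C(C)(C)C)CC(C)(C)CC1=O | intermediate
16 | tert-butyl (1S,3S,7S,11R)-3-[(tert-butyldimethylsilyl)oxy]-7-hydroxy-11-(methanesulfonyloxy)-5,5-dimethylbicyclo[5.4.0]undecane-1-carboxylate | O[C@]12CCC[C@@H](OS(C)(=O)=O)[C@@]1(C(=O)OC(C)(C)C)C[C@@H](O[Si](C)(C)C(C)(C)C)CC(C)(C)C2 | intermediate (key-step precursor)
17 | tert-butyl (1E,10S)-10-[(tert-butyldimethylsilyl)oxy]-8,8-dimethyl-6-oxocycloundec-1-ene-1-carboxylate | O=C1CCC/C=C(/C(=O)OC(C)(C)C)C[C@@H](O[Si](C)(C)C(C)(C)C)CC(C)(C)C1 | intermediate (key-step product)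
18 | tert-butyl (1E,10S)-10-hydroxy-8,8-dimethyl-6-oxocycloundec-1-ene-1-carboxylate | O=C1CCC/C=C(/C(=O)OC(C)(C)C)C[C@@H](O)CC(C)(C)C1 | intermediate
19 | angelic acid, (2Z)-2-methylbut-2-enoic acid | C/C=C(/C)C(=O)O | starting material
20 | (2Z)-2-methylbut-2-enoic 2,4,6-trichlorobenzoic anhydride | C/C=C(/C)C(=O)OC(=O)c1c(Cl)cc(Cl)cc1Cl | intermediate (not isolated)
21 | tert-butyl (1E,10S)-8,8-dimethyl-10-{[(2Z)-2-methylbut-2-enoyl]oxy}-6-oxocycloundec-1-ene-1-carboxylate | O=C1CCC/C=C(/C(=O)OC(C)(C)C)C[C@@H](OC(=O)/C(C)=C\C)CC(C)(C)C1 | intermediate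
22 | tert-butyl (1E,10S)-5-[(dimethylamino)methyl]-8,8-dimethyl-10-{[(2Z)-2-methylbut-2-enoyl]oxy}-6-oxocycloundec-1-ene-1-carboxylate (both epimers at the aminomethyl-bearing carbon) | CN(C)CC1CC/C=C(/C(=O)OC(C)(C)C)C[C@@H](OC(=O)/C(C)=C\C)CC(C)(C)CC1=O | intermediate (not isolated)
23 | trimethylammonium iodide of 22 (N-methylated Mannich base) | C[N+](C)(C)CC1CC/C=C(/C(=O)OC(C)(C)C)C[C@@H](OC(=O)/C(C)=C\C)CC(C)(C)CC1=O.[I-] | intermediate (not isolated)
24 | tert-butyl (1E,10S)-8,8-dimethyl-5-methylidene-10-{[(2Z)-2-methylbut-2-enoyl]oxy}-6-oxocycloundec-1-ene-1-carboxylate | C=C1CC/C=C(/C(=O)OC(C)(C)C)C[C@@H](OC(=O)/C(C)=C\C)CC(C)(C)CC1=O | intermediate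
25 | tert-butyl (1E,6S,10S)-6-hydroxy-8,8-dimethyl-5-methylidene-10-{[(2Z)-2-methylbut-2-enoyl]oxy}cycloundec-1-ene-1-carboxylate | C=C1CC/C=C(/C(=O)OC(C)(C)C)C[C@@H](OC(=O)/C(C)=C\C)CC(C)(C)C[C@@H]1O | intermediate
26 | trimethylsilyl (1E,6S,10S)-8,8-dimethyl-5-methylidene-10-{[(2Z)-2-methylbut-2-enoyl]oxy}-6-[(trimethylsilyl)oxy]cycloundec-1-ene-1-carboxylate | C=C1CC/C=C(/C(=O)O[Si](C)(C)C)C[C@@H](OC(=O)/C(C)=C\C)CC(C)(C)C[C@@H]1O[Si](C)(C)C | intermediate (not isolated)
27 | (1E,6S,10S)-6-hydroxy-8,8-dimethyl-5-methylidene-10-{[(2Z)-2-methylbut-2-enoyl]oxy}cycloundec-1-ene-1-carboxylic acid | C=C1CC/C=C(/C(=O)O)C[C@@H](OC(=O)/C(C)=C\C)CC(C)(C)C[C@@H]1O | target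

Total step count: 16. Longest linear sequence: 15 (steps 1–5 and 7–16; step 6 prepares the aldehyde).

Steps most likely to fail

Step 7 (titanium aldol). The aldehyde chain may orient unselectively in the chelated transition state, so that both C4 epimers form, and the quaternary aldol may partly revert by retro-aldol cleavage on work-up. A wrong ring face at C5 relative to C7 would not be fatal, because C4, C5 and C11 are all erased in step 11 and only their mutual relationship matters. The fallback sets out from 10 and returns at 16; it fixes C4 after ring closure by a hydroxyl-directed reduction. The aldol is run as in step 7 and the C4-epimeric aldol mixture F1 is silylated (Et3SiCl, imidazole) to the triethylsilyl ethers F2, exchanged to the iodides F3 (NaI, acetone) and cyclised with SmI2 to the bicyclic tertiary alcohols F4. Pyridinium p-toluenesulfonate in MeOH removes only the triethylsilyl group to give the diols F5, and Dess–Martin periodinane oxidises the secondary hydroxyl to the single C4 ketone F6. Me4NBH(OAc)3 in MeCN/AcOH then delivers hydride intramolecularly from the C11 oxygen (Evans–Saksena reduction) to give the trans-1,3-diol F7 with the (4R) carbinol, and selective mesylation of the secondary hydroxyl (MsCl, Et3N) gives 16. This sequence also keeps the mesylate away from SmI2.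

Step 11 (fragmentation). C5–C11 cleavage may run ahead of mesylate loss, so that the ring-opened ester enolate relaxes before it eliminates and the alkene geometry erodes. The fallback sets out from 16 and returns at 17; it removes the carbanion-stabilising ester before fragmenting. The tert-butyl ester of 16 is cleaved selectively with 85% aqueous H3PO4 in toluene to the hydroxy acid mesylate F8. Two equivalents of KN(SiMe3)2 give the carboxylate alkoxide dianion, in which a free C5 carbanion is no longer accessible, so only the concerted anti fragmentation remains and should give the keto acid F9 with the same geometry. tert-Butyl 2,2,2-trichloroacetimidate (cat. BF3·OEt2, CH2Cl2) re-forms the tert-butyl ester 17.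

Step 15 (CBS reduction). The conformation of the eleven-membered ring, not the oxazaborolidine, may decide which face of the C11 carbonyl is open, giving poor facial selectivity, or conjugate hydride addition to the exo-methylene ketone may compete. The fallback sets out from 24 and returns at 25. Substrate-controlled 1,2-reduction under Luche conditions (NaBH4, CeCl3·7H2O, MeOH, −40 °C) should give 25 together with its C11 epimer F10; the two are separated by chromatography, and F10 is oxidised back to 24 with MnO2 and recycled.

Further compounds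
F1 | step 7 | aldol 13 as both epimers at the carbinol carbon (C4) | ClCCCC(O)[C@@]1(C(=O)OC(C)(C)C)C[C@@H](O[Si](C)(C)C(C)(C)C)CC(C)(C)CC1=O
F2 | step 7 | triethylsilyl ethers of F1 | ClCCCC(O[Si](CC)(CC)CC)[C@@]1(C(=O)OC(C)(C)C)C[C@@H](O[Si](C)(C)C(C)(C)C)CC(C)(C)CC1=O
F3 | step 7 | primary iodides from F2 | ICCCC(O[Si](CC)(CC)CC)[C@@]1(C(=O)OC(C)(C)C)C[C@@H](O[Si](C)(C)C(C)(C)C)CC(C)(C)CC1=O
F4 | step 7 | cis-fused bicyclic C11 alcohols with C4 triethylsilyl ether (both C4 epimers) | O[C@]12CCCC(O[Si](CC)(CC)CC)[C@@]1(C(=O)OC(C)(C)C)C[C@@H](O[Si](C)(C)C(C)(C)C)CC(C)(C)C2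
F5 | step 7 | cis-fused bicyclic C4,C11-diols (both C4 epimers) | O[C@]12CCCC(O)[C@@]1(C(=O)OC(C)(C)C)C[C@@H](O[Si](C)(C)C(C)(C)C)CC(C)(C)C2
F6 | step 7 | cis-fused bicyclic C4 ketone with C11 hydroxyl (C5, C7, C11 as in 16) | O[C@]12CCCC(=O)[C@@]1(C(=O)OC(C)(C)C)C[C@@H](O[Si](C)(C)C(C)(C)C)CC(C)(C)C2
F7 | step 7 | trans-1,3-diol, 16 with a free (4R) hydroxyl in place of the mesylate | O[C@]12CCC[C@@H](O)[C@@]1(C(=O)OC(C)(C)C)C[C@@H](O[Si](C)(C)C(C)(C)C)CC(C)(C)C2
F8 | step 11 | free C5 carboxylic acid of 16 (mesylate, C11 hydroxyl, C7 silyl ether unchanged) | O[C@]12CCC[C@@H](OS(C)(=O)=O)[C@@]1(C(=O)O)C[C@@H](O[Si](C)(C)C(C)(C)C)CC(C)(C)C2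
F9 | step 11 | (1E,10S)-10-[(tert-butyldimethylsilyl)oxy]-8,8-dimethyl-6-oxocycloundec-1-ene-1-carboxylic acid | O=C1CCC/C=C(/C(=O)O)C[C@@H](O[Si](C)(C)C(C)(C)C)CC(C)(C)C1
F10 | step 15 | C11 epimer of 25, tert-butyl (1E,6R,10S)-6-hydroxy-8,8-dimethyl-5-methylidene-10-{[(2Z)-2-methylbut-2-enoyl]oxy}cycloundec-1-ene-1-carboxylate | C=C1CC/C=C(/C(=O)OC(C)(C)C)C[C@@H](OC(=O)/C(C)=C\C)CC(C)(C)C[C@H]1O
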